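**Assumption:** the chiral copper catalyst in step 1 is used as the enantiomer that delivers the (R)-configured quaternary centre.

## Retrosynthetic overview

1. Ring B (seven-membered enone) is closed last: enone ⇐ ring allylic alcohol ⇐ ring-closing metathesis of an allyl group with a 2-methylallylic alcohol arm, the latter grown from a dioxolane-masked aldehyde on the quaternary carbon.
2. Allylic acetate ⇐ CBS reduction of an isopropenyl ketone ⇐ isopropenyl Grignard opening of a γ-lactone.
3. Key C–C bond: γ-lactone ⇐ SmI2 ketyl–olefin coupling of the methyl-ketone carbonyl carbon with the β-carbon of methyl acrylate, run in the same flask as SmI2 removal of an α-acetoxy group; this sets the ring CH and the tertiary carbinol.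
4. α-Acetoxy methyl ketone ⇐ cyclopentanone + 1-ethoxyvinyllithium (acetyl anion equivalent).
5. Ring A (cyclopentane) is bought as 3-methylcyclopent-2-enone and elaborated by catalytic asymmetric conjugate addition/allylation; ring order: A first, B last.

## Route

Step 1
Reactants: 1 3-methylcyclopent-2-en-1-one; 2 (1,3-dioxolan-2-ylmethyl)magnesium bromide; 3 allyl iodide
Product: 5 (2R,3R)-3-(1,3-dioxolan-2-ylmethyl)-3-methyl-2-(prop-2-en-1-yl)cyclopentan-1-one, via magnesium enolate 4 (not isolated)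
Conditions: Cu(OTf)2 (3 mol%), 1-(1-hydroxy-4-methylpentan-2-yl)-3-(2,4,6-trimethylphenyl)-4,5-dihydro-1H-imidazol-3-ium hexafluorophosphate (4 mol%, enantiomer giving 3R), 2 (1.3 equiv), Et2O, 0 °C; then 3 (3 equiv), DMPU, −20 °C → rt
Reagents that add atoms: none
Why: Copper-catalysed asymmetric conjugate addition of the Grignard reagent to the trisubstituted enone sets the quaternary centre (3R) by catalyst control, and the regiodefined magnesium enolate 4 is allylated anti to the larger dioxolanylmethyl arm, which puts the allyl group cis to the methyl group (2R).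

Step 2
Reactants: 5; 6 ethyl vinyl ether
Product: 9 (1S,2R,3R)-1-acetyl-3-(1,3-dioxolan-2-ylmethyl)-3-methyl-2-(prop-2-en-1-yl)cyclopentyl acetate, via lithium alkoxide adduct 7 (not isolated), via enol ether acetate 8 (not isolated)
Conditions: 6, t-BuLi, THF, −78 → 0 °C; 5, −78 °C; Ac2O, −78 °C → rt; then 0.5 M HCl, THF, 0 °C
Reagents that add atoms: acetic anhydride CC(=O)OC(C)=O; water O
Why: 1-Ethoxyvinyllithium is an acetyl anion equivalent that adds 1,2 to the hindered cyclopentanone (as it does to steroidal 17-ketones), the tertiary alkoxide is acetylated in the flask and dilute acid unmasks the methyl ketone while the dioxolane survives; the C1 configuration shown (addition anti to the allyl group) is erased in step 3.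

Step 3
Reactants: 9; 10 methyl acrylate
Product: 12 (5S)-5-[(1S,2S,3R)-3-(1,3-dioxolan-2-ylmethyl)-3-methyl-2-(prop-2-en-1-yl)cyclopentyl]-5-methyloxolan-2-one, via cis methyl ketone 11 (not isolated)
Conditions: SmI2 (2.2 equiv), t-BuOH (3 equiv), THF, −78 °C, 10 min; then 10 (4 equiv), SmI2 (2.5 equiv), −78 → 0 °C; no HMPA
Reagents that add atoms: none
Why: Proposed new method: a one-flask merger of two known divalent-samarium reactions, in which reductive cleavage of the α-acetoxy ketone (closest known type: SmI2 cleavage of α-acyloxy ketones) gives a trivalent-samarium enolate that t-BuOH protonates on carbon from the face anti to the allyl group (kinetic protonation, giving the less stable cis ketone 11), and 11 then undergoes ketyl–olefin reductive coupling with methyl acrylate (closest known type: SmI2 ketone–acrylate γ-lactone synthesis), the carbonyl carbon reacting as a nucleophilic ketyl that bonds to the acrylate β-carbon on the Felkin–Anh face (anti to the allyl-bearing ring carbon) to set the 5S carbinol, while leaving out HMPA keeps 5-exo ketyl addition to the unactivated allyl group from competing.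

Step 4
Reactants: 12; 13 isopropenylmagnesium bromide
Product: 14 (6S)-6-[(1S,2S,3R)-3-(1,3-dioxolan-2-ylmethyl)-3-methyl-2-(prop-2-en-1-yl)cyclopentyl]-6-hydroxy-2-methylhept-1-en-3-one
Conditions: 13 (1.3 equiv), THF, −78 °C; pH 7 buffer at −78 °C
Reagents that add atoms: none
Why: Mono-addition of an alkenyl Grignard reagent to a γ-lactone at −78 °C (nucleophilic acyl substitution) stops at the stable magnesium hemiketal alkoxide, which gives the γ-hydroxy enone on quench without touching any stereocentre.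

Step 5
Reactants: 14
Product: 15 (3S,6S)-6-[(1S,2S,3R)-3-(1,3-dioxolan-2-ylmethyl)-3-methyl-2-(prop-2-en-1-yl)cyclopentyl]-2-methylhept-1-ene-3,6-diol
Conditions: (3aR)-1-methyl-3,3-diphenyltetrahydro-1H,3H-pyrrolo[1,2-c][1,3,2]oxazaborole [(R)-Me-CBS, 20 mol%], catecholborane (3 equiv), toluene, −78 °C; aq. NaOH work-up
Reagents that add atoms: none
Why: Corey–Bakshi–Shibata reduction with the (R)-oxazaborolidine treats isopropenyl as the large and the CH2 chain as the small group and gives the 3S allylic alcohol by reagent control, catecholborane at −78 °C leaves the alkenes alone, and material of the minor enantiomeric series from step 1 becomes a separable diastereomer.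

Step 6
Reactants: 15
Product: 16 (3S,6S)-6-[(1S,2S,3R)-3-(1,3-dioxolan-2-ylmethyl)-3-methyl-2-(prop-2-en-1-yl)cyclopentyl]-6-hydroxy-2-methylhept-1-en-3-yl acetate
Conditions: Ac2O (1.5 equiv), pyridine, DMAP (5 mol%), CH2Cl2, 0 °C
Reagents that add atoms: acetic anhydride CC(=O)OC(C)=O
Why: Nucleophile-catalysed acylation is selective for the secondary allylic alcohol over the hindered tertiary alcohol.

Step 7
Reactants: 16
Product: 17 (3S,6S)-6-hydroxy-2-methyl-6-[(1S,2S,3R)-3-methyl-3-(2-oxoethyl)-2-(prop-2-en-1-yl)cyclopentyl]hept-1-en-3-yl acetate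
Conditions: PPTS (0.3 equiv), acetone/H2O 10:1, 50 °C
Reagents that add atoms: water O
Why: Mild acid-catalysed acetal hydrolysis frees the aldehyde without ionising the tertiary alcohol or the allylic acetate.

Step 8
Reactants: 17; 18 2-bromopropene
Product: 19 (3S,6S)-6-hydroxy-6-[(1S,2S,3R)-3-(2-hydroxy-3-methylbut-3-en-1-yl)-3-methyl-2-(prop-2-en-1-yl)cyclopentyl]-2-methylhept-1-en-3-yl acetate (both epimers at the new carbinol)
Conditions: 18 (4 equiv), CrCl2 (8 equiv), NiCl2 (2 mol%), DMF, rt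
Reagents that add atoms: none
Why: Nozaki–Hiyama–Kishi addition of the alkenylchromium reagent is selective for the aldehyde over the acetate and tolerates free hydroxyl groups, and the unselective new carbinol does not matter because it is oxidised in step 10.

Step 9
Reactants: 19
Product: 20 (3S,6S)-6-hydroxy-6-[(1S,3aR,8aS)-5-hydroxy-3a,6-dimethyl-1,2,3,3a,4,5,8,8a-octahydroazulen-1-yl]-2-methylhept-1-en-3-yl acetate (both epimers at ring C5)
Conditions: second-generation Grubbs catalyst (5 mol%), CH2Cl2 (2 mM), 40 °C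
Reagents that add atoms: none
Why: Ring-closing metathesis between the monosubstituted allyl alkene and the 1,1-disubstituted alkene of the allylic alcohol closes the trans-fused seven-membered ring as a trisubstituted cycloheptenol, whereas the hindered side-chain isopropenyl group next to the acetate could only close a nine-membered ring.

Step 10
Reactants: 20
Product: 21 (3S,6S)-6-[(1S,3aR,8aS)-3a,6-dimethyl-5-oxo-1,2,3,3a,4,5,8,8a-octahydroazulen-1-yl]-6-hydroxy-2-methylhept-1-en-3-yl acetate (CNP0193642.1)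
Conditions: MnO2 (20 equiv), CH2Cl2, rt
Reagents that add atoms: none
Why: MnO2 oxidises the ring allylic alcohol chemoselectively to the enone, leaving the tertiary alcohol and the acetate untouched.

## Compound list

1 | 3-methylcyclopent-2-en-1-one | CC1=CC(=O)CC1 | starting material
2 | (1,3-dioxolan-2-ylmethyl)magnesium bromide | Br[Mg]CC1OCCO1 | starting material
3 | allyl iodide (3-iodoprop-1-ene) | C=CCI | starting material
4 | bromomagnesium (3R)-3-(1,3-dioxolan-2-ylmethyl)-3-methylcyclopent-1-en-1-olate | Br[Mg]OC1=C[C@@](C)(CC2OCCO2)CC1 | intermediate (not isolated)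
5 | (2R,3R)-3-(1,3-dioxolan-2-ylmethyl)-3-methyl-2-(prop-2-en-1-yl)cyclopentan-1-one | O=C1CC[C@](C)(CC2OCCO2)[C@H]1CC=C | intermediate
6 | ethyl vinyl ether | C=COCC | starting material
7 | lithium (1S,2R,3R)-3-(1,3-dioxolan-2-ylmethyl)-1-(1-ethoxyethenyl)-3-methyl-2-(prop-2-en-1-yl)cyclopentan-1-olate | C=C(OCC)[C@]1(O[Li])CC[C@](C)(CC2OCCO2)[C@H]1CC=C | intermediate (not isolated)
8 | (1S,2R,3R)-3-(1,3-dioxolan-2-ylmethyl)-1-(1-ethoxyethenyl)-3-methyl-2-(prop-2-en-1-yl)cyclopentyl acetate | C=C(OCC)[C@]1(OC(C)=O)CC[C@](C)(CC2OCCO2)[C@H]1CC=C | intermediate (not isolated)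
9 | (1S,2R,3R)-1-acetyl-3-(1,3-dioxolan-2-ylmethyl)-3-methyl-2-(prop-2-en-1-yl)cyclopentyl acetate | CC(=O)[C@]1(OC(C)=O)CC[C@](C)(CC2OCCO2)[C@H]1CC=C | intermediate
10 | methyl acrylate | C=CC(=O)OC | starting material
11 | 1-[(1S,2S,3R)-3-(1,3-dioxolan-2-ylmethyl)-3-methyl-2-(prop-2-en-1-yl)cyclopentyl]ethan-1-one (acetyl cis to allyl) | CC(=O)[C@H]1CC[C@](C)(CC2OCCO2)[C@H]1CC=C | intermediate (not isolated)
12 | (5S)-5-[(1S,2S,3R)-3-(1,3-dioxolan-2-ylmethyl)-3-methyl-2-(prop-2-en-1-yl)cyclopentyl]-5-methyloxolan-2-one | O=C1CC[C@](C)(O1)[C@H]2CC[C@](C)(CC3OCCO3)[C@H]2CC=C | intermediate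
13 | isopropenylmagnesium bromide (prop-1-en-2-ylmagnesium bromide) | C=C(C)[Mg]Br | starting material
14 | (6S)-6-[(1S,2S,3R)-3-(1,3-dioxolan-2-ylmethyl)-3-methyl-2-(prop-2-en-1-yl)cyclopentyl]-6-hydroxy-2-methylhept-1-en-3-one | C=C(C)C(=O)CC[C@](C)(O)[C@H]1CC[C@](C)(CC2OCCO2)[C@H]1CC=C | intermediate
15 | (3S,6S)-6-[(1S,2S,3R)-3-(1,3-dioxolan-2-ylmethyl)-3-methyl-2-(prop-2-en-1-yl)cyclopentyl]-2-methylhept-1-ene-3,6-diol | C=C(C)[C@H](CC[C@](C)(O)[C@H]1CC[C@](C)(CC2OCCO2)[C@H]1CC=C)O | intermediate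
16 | (3S,6S)-6-[(1S,2S,3R)-3-(1,3-dioxolan-2-ylmethyl)-3-methyl-2-(prop-2-en-1-yl)cyclopentyl]-6-hydroxy-2-methylhept-1-en-3-yl acetate | C=C(C)[C@H](CC[C@](C)(O)[C@H]1CC[C@](C)(CC2OCCO2)[C@H]1CC=C)OC(C)=O | intermediate
17 | (3S,6S)-6-hydroxy-2-methyl-6-[(1S,2S,3R)-3-methyl-3-(2-oxoethyl)-2-(prop-2-en-1-yl)cyclopentyl]hept-1-en-3-yl acetate | C=C(C)[C@H](CC[C@](C)(O)[C@H]1CC[C@](C)(CC=O)[C@H]1CC=C)OC(C)=O | intermediate
18 | 2-bromopropene | C=C(C)Br | starting material
19 | (3S,6S)-6-hydroxy-6-[(1S,2S,3R)-3-(2-hydroxy-3-methylbut-3-en-1-yl)-3-methyl-2-(prop-2-en-1-yl)cyclopentyl]-2-methylhept-1-en-3-yl acetate, both epimers at the new carbinol | C=C(C)[C@H](CC[C@](C)(O)[C@H]1CC[C@](C)(CC(O)C(C)=C)[C@H]1CC=C)OC(C)=O | intermediate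
20 | (3S,6S)-6-hydroxy-6-[(1S,3aR,8aS)-5-hydroxy-3a,6-dimethyl-1,2,3,3a,4,5,8,8a-octahydroazulen-1-yl]-2-methylhept-1-en-3-yl acetate, both epimers at ring C5 | C=C(C)[C@H](CC[C@](C)(O)[C@H]1CC[C@]2(C)CC(O)C(C)=CC[C@@H]12)OC(C)=O | intermediate
21 | (3S,6S)-6-[(1S,3aR,8aS)-3a,6-dimethyl-5-oxo-1,2,3,3a,4,5,8,8a-octahydroazulen-1-yl]-6-hydroxy-2-methylhept-1-en-3-yl acetate | C=C(C)[C@H](CC[C@](C)(O)[C@H]1CC[C@]2(C)CC(=O)C(C)=CC[C@@H]12)OC(C)=O | target

## Step count and risks

Total step count: 10. Longest linear sequence: 10.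

The three steps most likely to fail:

**Step 1.** The enantioselectivity of copper-catalysed addition of a functionalised Grignard reagent to a five-membered enone, and the diastereoselectivity of the allylation, are both uncertain. The fallback sets out from 2 and comes back at 5, and inverts the order in which the two substituents reach the quaternary carbon so that the well-behaved methyl group is delivered asymmetrically. Grignard reagent 2 is added to commercial 3-ethoxycyclopent-2-en-1-one F1, and brief cold dilute HCl gives 3-(1,3-dioxolan-2-ylmethyl)cyclopent-2-en-1-one F2 (Stork–Danheiser transposition). Copper-catalysed asymmetric conjugate addition of AlMe3 (Cu(OTf)2, chiral phosphoramidite ligand, −78 → −30 °C), with the aluminium enolate trapped by TMSOTf, gives {[(3R)-3-(1,3-dioxolan-2-ylmethyl)-3-methylcyclopent-1-en-1-yl]oxy}trimethylsilane F3. MeLi then releases the lithium enolate, which is allylated with 3 and DMPU to give 5.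

**Step 3.** The one-flask cascade can fail through the wrong face of protonation, ketyl cyclisation onto the allyl group, or poor facial control in the coupling. The fallback sets out from 5 and comes back at 12, and replaces the radical cascade by separate two-electron steps.
- KN(SiMe3)2 and PhNTf2 give the less substituted enol triflate (4R,5R)-4-(1,3-dioxolan-2-ylmethyl)-4-methyl-5-(prop-2-en-1-yl)cyclopent-1-en-1-yl trifluoromethanesulfonate F4.
- Heck-type acylation with butyl vinyl ether (Pd(OAc)2, 1,3-bis(diphenylphosphino)propane, Et3N, DMF, 80 °C; then dilute HCl) gives 1-[(4R,5R)-4-(1,3-dioxolan-2-ylmethyl)-4-methyl-5-(prop-2-en-1-yl)cyclopent-1-en-1-yl]ethan-1-one F5.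
- Conjugate reduction with the copper hydride [(Ph3P)CuH]6 and cold kinetic protonation gives 11, which is isolated here.
- Felkin–Anh addition of the titanium ester homoenolate, made from (1-ethoxycyclopropoxy)trimethylsilane and TiCl4 and tempered with Ti(OiPr)4, gives ethyl (4S)-4-[(1S,2S,3R)-3-(1,3-dioxolan-2-ylmethyl)-3-methyl-2-(prop-2-en-1-yl)cyclopentyl]-4-hydroxypentanoate F6, which closes to lactone 12 on mild acid work-up.

**Step 5.** The free tertiary hydroxyl, or a cyclic hemiketal form of 14, may erode the selectivity of the reduction. The fallback sets out from 12 and comes back at 15, and sets the secondary carbinol by reagent-controlled lithiation–borylation instead of ketone reduction.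
- LiAlH4 reduces 12 to (4S)-4-[(1S,2S,3R)-3-(1,3-dioxolan-2-ylmethyl)-3-methyl-2-(prop-2-en-1-yl)cyclopentyl]pentane-1,4-diol F7.
- N,N-Diisopropylcarbamoyl chloride with Et3N acylates only the primary alcohol to give (4S)-4-[(1S,2S,3R)-3-(1,3-dioxolan-2-ylmethyl)-3-methyl-2-(prop-2-en-1-yl)cyclopentyl]-4-hydroxypentyl N,N-di(propan-2-yl)carbamate F8.
- s-BuLi with sparteine (the enantiomer that leads to 3S; one extra equivalent of base for the tertiary alkoxide; Et2O, −78 °C), then isopropenylboronic acid pinacol ester and warming with MgBr2, gives by 1,2-metallate rearrangement 2-[(3S,6S)-6-[(1S,2S,3R)-3-(1,3-dioxolan-2-ylmethyl)-3-methyl-2-(prop-2-en-1-yl)cyclopentyl]-6-hydroxy-2-methylhept-1-en-3-yl]-4,4,5,5-tetramethyl-1,3,2-dioxaborolane F9.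
- F9 is oxidised with H2O2/NaOH, with retention, to 15.

## Further compounds

F1 | step 1 | 3-ethoxycyclopent-2-en-1-one | CCOC1=CC(=O)CC1
F2 | step 1 | 3-(1,3-dioxolan-2-ylmethyl)cyclopent-2-en-1-one | O=C1C=C(CC2OCCO2)CC1
F3 | step 1 | {[(3R)-3-(1,3-dioxolan-2-ylmethyl)-3-methylcyclopent-1-en-1-yl]oxy}trimethylsilane | C[Si](C)(C)OC1=C[C@@](C)(CC2OCCO2)CC1
F4 | step 3 | (4R,5R)-4-(1,3-dioxolan-2-ylmethyl)-4-methyl-5-(prop-2-en-1-yl)cyclopent-1-en-1-yl trifluoromethanesulfonate | O=S(=O)(OC1=CC[C@](C)(CC2OCCO2)[C@H]1CC=C)C(F)(F)F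
F5 | step 3 | 1-[(4R,5R)-4-(1,3-dioxolan-2-ylmethyl)-4-methyl-5-(prop-2-en-1-yl)cyclopent-1-en-1-yl]ethan-1-one | CC(=O)C1=CC[C@](C)(CC2OCCO2)[C@H]1CC=C
F6 | step 3 | ethyl (4S)-4-[(1S,2S,3R)-3-(1,3-dioxolan-2-ylmethyl)-3-methyl-2-(prop-2-en-1-yl)cyclopentyl]-4-hydroxypentanoate | CCOC(=O)CC[C@](C)(O)[C@H]1CC[C@](C)(CC2OCCO2)[C@H]1CC=C
F7 | step 5 | (4S)-4-[(1S,2S,3R)-3-(1,3-dioxolan-2-ylmethyl)-3-methyl-2-(prop-2-en-1-yl)cyclopentyl]pentane-1,4-diol | OCCC[C@](C)(O)[C@H]1CC[C@](C)(CC2OCCO2)[C@H]1CC=C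
F8 | step 5 | (4S)-4-[(1S,2S,3R)-3-(1,3-dioxolan-2-ylmethyl)-3-methyl-2-(prop-2-en-1-yl)cyclopentyl]-4-hydroxypentyl N,N-di(propan-2-yl)carbamate | CC(C)N(C(C)C)C(=O)OCCC[C@](C)(O)[C@H]1CC[C@](C)(CC2OCCO2)[C@H]1CC=C
F9 | step 5 | 2-[(3S,6S)-6-[(1S,2S,3R)-3-(1,3-dioxolan-2-ylmethyl)-3-methyl-2-(prop-2-en-1-yl)cyclopentyl]-6-hydroxy-2-methylhept-1-en-3-yl]-4,4,5,5-tetramethyl-1,3,2-dioxaborolane | C=C(C)[C@H](CC[C@](C)(O)[C@H]1CC[C@](C)(CC2OCCO2)[C@H]1CC=C)B3OC(C)(C)C(C)(C)O3
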